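Ring C of the flavan unit is opened at C3–C4. C4 is the benzylic carbon para to O7 (and ortho to O1) of ring A, so with ring A written as a para-quinone methide it becomes a 1,6-acceptor. C3 is made the α-carbon of an enal-derived enamine, and its hydroxyl is the Baeyer–Villiger retron of a formyl group. One iminium–enamine cascade then joins a diarylcarbinol, which already carries the protected flavonol on C4, with a cinnamaldehyde: oxa-Michael addition forms O1–C2 and the tethered enamine closes C3–C4 onto the quinone methide, setting C2, C3 and C4 together.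

Key step: step 7

Remark: gossypetin is taken as a purchasable flavonol; the flavan locants (O1, C2, C3, C4, C4a, C5–C8, C8a; ring A, ring C) are used for these atoms in all precursors.

Step 1
Reactants: 1 gossypetin
Product: 2 gossypetin 3,7,8,3',4'-pentabenzyl ether (5-OH free)
Conditions: BnBr, K2CO3, DMF (degassed), Ar, rt
Reagents that add atoms: benzyl bromide BrCc1ccccc1
Why: Williamson etherification in which the 5-OH, hydrogen-bonded to the C4 carbonyl and the least reactive hydroxyl, should stay free, while degassing protects the 5,8-dihydroxy ring from air oxidation.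

Step 2
Reactants: 2 gossypetin pentabenzyl ether
Product: 3 flavonol 5-triflate
Conditions: Tf2O, pyridine, CH2Cl2, 0 °C → rt
Reagents that add atoms: trifluoromethanesulfonic anhydride O=S(=O)(OS(=O)(=O)C(F)(F)F)C(F)(F)F
Why: O-sulfonylation of the one remaining (chelated) phenol gives the aryl triflate that serves as the handle for C–C bond formation at C5 of the flavonol.

Step 3
Reactants: 3 flavonol 5-triflate
Product: 4 flavonol-5-carbaldehyde
Conditions: Pd(OAc)2, dppp, CO (1 atm), Et3SiH, Et3N, DMF, 70 °C
Reagents that add atoms: carbon monoxide [C-]#[O+]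
Why: Palladium-catalysed reductive carbonylation of an aryl triflate (oxidative addition to zerovalent palladium, CO insertion, hydride transfer from the silane) installs the formyl carbon that becomes C4 of the flavan, and benzyl ethers and the pyranone are inert to it.

Step 4
Reactants: 5 pyrogallol
Product: 6 2-(benzyloxy)benzene-1,3-diol
Conditions: BnBr (1 equiv), Li2CO3, DMF, Ar, 50 °C
Reagents that add atoms: benzyl bromide BrCc1ccccc1
Why: Williamson mono-etherification that should go to the central oxygen, because the central hydroxyl is the most acidic (its phenoxide is hydrogen-bonded from both neighbours); outer ethers are removed by chromatography.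

Step 5
Reactants: 4 flavonol-5-carbaldehyde; 6 2-(benzyloxy)benzene-1,3-diol
Product: 7 racemic diarylcarbinol (ring A diphenol joined to the flavonol through the future C4)
Conditions: 6, EtMgBr (2 equiv per 6), Et2O, 0 °C; then CH2Cl2, 4, 0 °C → rt; pH 7 buffer, used without acidic chromatography
Reagents that add atoms: none
Why: Ortho-selective hydroxyalkylation of a bromomagnesium phenoxide by an aromatic aldehyde through a chelated six-membered transition state; C4 and C6 of 6 are equivalent and the only activated positions, the pyranone is not attacked, and the racemic carbinol centre is erased in step 7.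

Step 6
Reactants: 8 3,4-bis(benzyloxy)benzaldehyde
Product: 9 (E)-3,4-bis(benzyloxy)cinnamaldehyde
Conditions: Ph3P=CHCHO, toluene, 80 °C
Reagents that add atoms: (triphenylphosphoranylidene)acetaldehyde O=CC=P(c1ccccc1)(c1ccccc1)c1ccccc1
Why: Wittig olefination with a stabilised formyl ylide, which should give the (E)-enal.

Step 7
Reactants: 7 racemic diarylcarbinol; 9 (E)-3,4-bis(benzyloxy)cinnamaldehyde
Product: 11 (2S,3S,4R)-8-(benzyloxy)-2-[3,4-bis(benzyloxy)phenyl]-7-hydroxy-4-(pentabenzyloxyflavon-5-yl)chromane-3-carbaldehyde, via para-quinone methide 10 (not isolated)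
Conditions: (S)-2-[diphenyl(trimethylsilyloxy)methyl]pyrrolidine (20 mol%), PhCO2H (20 mol%), 9 (1.5 equiv), toluene (0.02 M), Ar, rt
Reagents that add atoms: none
Why: The amine condenses with 9 to an (E)-iminium ion, the phenolic O1–H of 7 (ortho to the carbinol carbon) adds reversibly to its β-carbon (oxa-Michael) to give an enamine, and acid-assisted loss of water from the para-hydroxybenzhydrol unit (in either order) gives the ring A para-quinone methide 10, whose methide carbon C4 is attacked in a 1,6-sense by the enamine carbon C3 with rearomatisation of ring A and hydrolytic release of the catalyst. The closest known reaction type is the aminocatalytic domino oxa-Michael/1,6-conjugate addition of hydroxyaryl para-quinone methides with enals, combined with in situ generation of para-quinone methides from para-hydroxybenzyl alcohols. Ring C closes at C3–C4 as a 6-endo-trig addition with respect to the exocyclic C4=C4a bond (6-enolexo for the enamine). C2 is controlled by the catalyst, O1 adding to the iminium face remote from the CPh2(OSiMe3) group of the (S)-amine, which should give 2S; C3 and C4 follow from a chair-like closure with the C2 aryl, the enamine carbon and the flavonyl group pseudo-equatorial (2,3-trans-3,4-trans), and C3 can further equilibrate to this all-equatorial isomer through the enamine. The step needs O1 and not O7 to be the productive nucleophile and intramolecular capture of 10 to beat intermolecular arylation: the O7 adduct cannot cyclise and reverts, the reversible oxa-Michael step is funnelled through the irreversible ring closure, and high dilution keeps 10 from reacting with a second molecule.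

Step 8
Reactants: 11 chromane-3-carbaldehyde
Product: 13 (2R,3S,4R)-8-(benzyloxy)-2-[3,4-bis(benzyloxy)phenyl]-4-(pentabenzyloxyflavon-5-yl)chromane-3,7-diol, via formate ester 12 (not isolated)
Conditions: mCPBA, NaHCO3, CH2Cl2, 0 °C; then K2CO3 (cat.), MeOH, 0 °C
Reagents that add atoms: meta-chloroperoxybenzoic acid O=C(OO)c1cccc(Cl)c1
Why: Baeyer–Villiger oxidation of an α-branched aldehyde, in which the secondary carbon C3 migrates to oxygen with retention to give formate 12, whose methanolysis frees the C3 hydroxyl, so C3 keeps the configuration set in step 7.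

Step 9
Reactants: 13 protected flavan-3-ol–flavonol
Product: 14 target
Conditions: H2 (1 atm), Pd(OH)2/C, THF/MeOH, rt
Reagents that add atoms: none
Why: Catalytic hydrogenolysis of the eight benzyl ethers under the neutral conditions used for benzylated catechins and flavonols, which should leave the benzylic C2–O1 bond, the C4–aryl bonds, the pyranone and the three stereocentres untouched.

Compound list
1 | gossypetin (3,5,7,8,3',4'-hexahydroxyflavone) | O=c1c(O)c(-c2ccc(O)c(O)c2)oc2c(O)c(O)cc(O)c12 | starting material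
2 | 3,7,8-tris(benzyloxy)-2-[3,4-bis(benzyloxy)phenyl]-5-hydroxy-4H-chromen-4-one | O=c1c(OCc2ccccc2)c(-c2ccc(OCc3ccccc3)c(OCc3ccccc3)c2)oc2c(OCc3ccccc3)c(OCc3ccccc3)cc(O)c12 | intermediate
3 | 3,7,8-tris(benzyloxy)-2-[3,4-bis(benzyloxy)phenyl]-4-oxo-4H-chromen-5-yl trifluoromethanesulfonate | O=c1c(OCc2ccccc2)c(-c2ccc(OCc3ccccc3)c(OCc3ccccc3)c2)oc2c(OCc3ccccc3)c(OCc3ccccc3)cc(OS(=O)(=O)C(F)(F)F)c12 | intermediate
4 | 3,7,8-tris(benzyloxy)-2-[3,4-bis(benzyloxy)phenyl]-4-oxo-4H-chromene-5-carbaldehyde | O=c1c(OCc2ccccc2)c(-c2ccc(OCc3ccccc3)c(OCc3ccccc3)c2)oc2c(OCc3ccccc3)c(OCc3ccccc3)cc(C=O)c12 | intermediate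
5 | pyrogallol (benzene-1,2,3-triol) | Oc1cccc(O)c1O | starting material
6 | 2-(benzyloxy)benzene-1,3-diol | Oc1cccc(O)c1OCc1ccccc1 | intermediate
7 | racemic [3-(benzyloxy)-2,4-dihydroxyphenyl]{3,7,8-tris(benzyloxy)-2-[3,4-bis(benzyloxy)phenyl]-4-oxo-4H-chromen-5-yl}methanol | O=c1c(OCc2ccccc2)c(-c2ccc(OCc3ccccc3)c(OCc3ccccc3)c2)oc2c(OCc3ccccc3)c(OCc3ccccc3)cc(C(O)c3ccc(O)c(OCc4ccccc4)c3O)c12 | intermediate
8 | 3,4-bis(benzyloxy)benzaldehyde | O=Cc1ccc(OCc2ccccc2)c(OCc2ccccc2)c1 | starting material
9 | (E)-3-[3,4-bis(benzyloxy)phenyl]prop-2-enal | O=C/C=C/c1ccc(OCc2ccccc2)c(OCc2ccccc2)c1 | intermediate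
10 | para-quinone methide (not isolated, methide geometry not defined): 2-(benzyloxy)-3-hydroxy-4-({3,7,8-tris(benzyloxy)-2-[3,4-bis(benzyloxy)phenyl]-4-oxo-4H-chromen-5-yl}methylidene)cyclohexa-2,5-dien-1-one | O=C1C=CC(=Cc2cc(OCc3ccccc3)c(OCc3ccccc3)c3oc(-c4ccc(OCc5ccccc5)c(OCc5ccccc5)c4)c(OCc4ccccc4)c(=O)c23)C(O)=C1OCc1ccccc1 | intermediate
11 | (2S,3S,4R)-8-(benzyloxy)-2-[3,4-bis(benzyloxy)phenyl]-7-hydroxy-4-{3,7,8-tris(benzyloxy)-2-[3,4-bis(benzyloxy)phenyl]-4-oxo-4H-chromen-5-yl}chromane-3-carbaldehyde (2,3-trans-3,4-trans) | O=c1c(OCc2ccccc2)c(-c2ccc(OCc3ccccc3)c(OCc3ccccc3)c2)oc2c(OCc3ccccc3)c(OCc3ccccc3)cc([C@@H]3c4ccc(O)c(OCc5ccccc5)c4O[C@H](c4ccc(OCc5ccccc5)c(OCc5ccccc5)c4)[C@H]3C=O)c12 | intermediate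
12 | formate ester (not isolated): (2R,3S,4R)-8-(benzyloxy)-2-[3,4-bis(benzyloxy)phenyl]-7-hydroxy-4-{3,7,8-tris(benzyloxy)-2-[3,4-bis(benzyloxy)phenyl]-4-oxo-4H-chromen-5-yl}chroman-3-yl formate | O=c1c(OCc2ccccc2)c(-c2ccc(OCc3ccccc3)c(OCc3ccccc3)c2)oc2c(OCc3ccccc3)c(OCc3ccccc3)cc([C@@H]3c4ccc(O)c(OCc5ccccc5)c4O[C@H](c4ccc(OCc5ccccc5)c(OCc5ccccc5)c4)[C@H]3OC=O)c12 | intermediate
13 | (2R,3S,4R)-8-(benzyloxy)-2-[3,4-bis(benzyloxy)phenyl]-4-{3,7,8-tris(benzyloxy)-2-[3,4-bis(benzyloxy)phenyl]-4-oxo-4H-chromen-5-yl}chromane-3,7-diol | O=c1c(OCc2ccccc2)c(-c2ccc(OCc3ccccc3)c(OCc3ccccc3)c2)oc2c(OCc3ccccc3)c(OCc3ccccc3)cc([C@@H]3c4ccc(O)c(OCc5ccccc5)c4O[C@H](c4ccc(OCc5ccccc5)c(OCc5ccccc5)c4)[C@H]3O)c12 | intermediate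
14 | 2-(3,4-dihydroxyphenyl)-5-[(2R,3S,4R)-2-(3,4-dihydroxyphenyl)-3,7,8-trihydroxychroman-4-yl]-3,7,8-trihydroxy-4H-chromen-4-one (CNP0395591.2) | O=c1c(O)c(-c2ccc(O)c(O)c2)oc2c(O)c(O)cc([C@@H]3c4ccc(O)c(O)c4O[C@H](c4ccc(O)c(O)c4)[C@H]3O)c12 | target

Total step count: 9. Longest linear sequence: 7 steps (steps 1, 2, 3, 5, 7, 8, 9).

Steps most likely to fail

Step 7. The quinone methide 10 may be intercepted by the electron-rich ring A of a second molecule (oligomerisation) before the cascade closes the ring, and enantiopurity may erode through the reversible oxa-Michael step or retro-oxa-Michael opening of 11.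

Step 5. The electron-rich carbinol may ionise during reaction or purification and arylate a second molecule of 6 to a triarylmethane. The fallback sets out from 4 and 6 and returns at 10. A three-component condensation of 4, 6 and p-toluenesulfinic acid (from its sodium salt in HCO2H/H2O, rt), in which sulfinate traps the benzylic cation faster than the arene, should give the stable racemic sulfone F1. In the flask of step 7, F1 with aqueous NaHCO3 (biphasic with toluene) loses sulfinate by 1,6-elimination to release the quinone methide 10 slowly.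

Step 8. Hydride migration may compete with migration of C3 and give the carboxylic acid, and the peracid may oxidise the free 7-hydroxy ring.

Further compounds
F1 | step 5 | racemic 5-{[3-(benzyloxy)-2,4-dihydroxyphenyl](4-methylbenzenesulfonyl)methyl}-3,7,8-tris(benzyloxy)-2-[3,4-bis(benzyloxy)phenyl]-4H-chromen-4-one | Cc1ccc(cc1)S(=O)(=O)C(c1ccc(O)c(OCc2ccccc2)c1O)c1cc(OCc2ccccc2)c(OCc2ccccc2)c2oc(-c3ccc(OCc4ccccc4)c(OCc4ccccc4)c3)c(OCc3ccccc3)c(=O)c12
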